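## Retrosynthetic overview
1. Target 22 ⇐ 7-ketone 18: Mannich base at C8, axial reduction of the 7-ketone, Cope elimination (gives C8=CH2 and 7α-OH).
2. 18 ⇐ cross-conjugated dienone 17 (double conjugate reduction sets 5α-H and 9α-H) ⇐ β-bromodienone 13 + the (Z)-C5 side chain from enynol 14 (B-alkyl Suzuki).
3. Key step, 13 ⇐ 12: a silyl-protected p-cresol-type ring attacks a tethered terminal epoxide through its methyl-bearing para carbon. The arene is dearomatised to the dienone, ring A and the C10 quaternary centre form, and the C2 hydroxyl is delivered.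
4. 12 ⇐ lactone 8 (chloromethyl ketone, acetate, CBS reduction, epoxide closure) ⇐ asymmetric conjugate arylation of butenolide 5 with the mono-metalated symmetric dibromide 4 (sets C4) ⇐ 2,6-dibromotoluene 1.
5. Ring order: ring B is the starting benzene ring; ring A closes in the key step.

Assumption: the target is read as 2α,7α,15-trihydroxylabda-8(17),13Z-dien-19-yl acetate (2R,4S,5R,7R,9R,10S); labdane numbering (C1–C20) is used in the comments, and 1, 5 and 14 are taken as commercial.

## Route

Step 1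
Reactants: 1 2,6-dibromotoluene
Product: 3 3,5-dibromo-4-methylphenol, via aryl pinacol boronate 2 (not isolated)
Conditions: [Ir(OMe)(cod)]2 (1.5 mol %), 4,4'-di-tert-butyl-2,2'-bipyridine, B2pin2, THF, 80 °C; then KHSO5 (Oxone), acetone/H2O, rt
Reagents that add atoms: bis(pinacolato)diboron (Bpin of 2), CC1(C)OB(OC1(C)C)B1OC(C)(C)C(C)(C)O1; potassium peroxymonosulfate (O of 3), [K+].[O-]S(=O)(=O)OO
Why: Sterically controlled iridium-catalysed C–H borylation of a 1,2,3-trisubstituted arene takes only the C–H flanked by two hydrogens, and one-pot oxidation of the C–B bond gives the phenol; no stereocentre.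

Step 2
Reactants: 3 3,5-dibromo-4-methylphenol
Product: 4 (3,5-dibromo-4-methylphenoxy)triisopropylsilane
Conditions: i-Pr3SiCl, imidazole, DMF, rt
Reagents that add atoms: chlorotriisopropylsilane, CC(C)[Si](Cl)(C(C)C)C(C)C
Why: Standard phenol silylation; the bulky silyl ether survives the organometallic steps and later shields the ortho carbons in the key step.

Step 3
Reactants: 4 (3,5-dibromo-4-methylphenoxy)triisopropylsilane; 5 4-methylfuran-2(5H)-one
Product: 8 (S)-4-[3-bromo-2-methyl-5-(triisopropylsilyloxy)phenyl]-4-methyldihydrofuran-2(3H)-one, via aryllithium 6 (not isolated), via aryl(dimethyl)alane 7 (not isolated)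
Conditions: n-BuLi (1.0 equiv), Et2O, −78 °C; Me2AlCl, −78 °C → rt; then 5, [RhCl(cod)]2 (3 mol %), (S)-BINAP (7 mol %), THF, 50 °C; aq. potassium sodium tartrate
Reagents that add atoms: n-butyllithium (Li of 6), [Li]CCCC; chlorodimethylalane (AlMe2 of 7), C[Al](C)Cl
Why: Mono Br/Li exchange on the symmetric dibromide and transmetalation give an aryl alane, the nucleophile class that tolerates ortho substituents in rhodium/BINAP-catalysed asymmetric conjugate addition; the aryl–rhodium species adds to the β-carbon of 5 on the ligand-selected face and sets the quaternary C4 centre (the BINAP enantiomer giving S is to be confirmed on the first run).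

Step 4
Reactants: 8 the (S)-lactone
Product: 9 (S)-4-[3-bromo-2-methyl-5-(triisopropylsilyloxy)phenyl]-1-chloro-5-hydroxy-4-methylpentan-2-one
Conditions: ICH2Cl, MeLi·LiBr, THF, −78 °C; aq. NH4Cl at −78 °C
Reagents that add atoms: chloroiodomethane, ClCI
Why: Chloromethyllithium made in situ adds once to the lactone because the cyclic lithium hemiketalate persists until the quench (ester-to-chloromethyl-ketone homologation); it delivers C1, unmasks the C19 hydroxyl and leaves C4 untouched.

Step 5
Reactants: 9 the hydroxy chloromethyl ketone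
Product: 10 (S)-2-[3-bromo-2-methyl-5-(triisopropylsilyloxy)phenyl]-5-chloro-2-methyl-4-oxopentyl acetate
Conditions: Ac2O, pyridine, DMAP (cat.), CH2Cl2, 0 °C
Reagents that add atoms: acetic anhydride, CC(=O)OC(C)=O
Why: Acylation of the only free hydroxyl (the open-chain primary alcohol reacts; the hemiketal form is drained by equilibrium) installs the C19 acetate of the target at the one stage where no other hydroxyl exists.

Step 6
Reactants: 10 the acetoxy chloromethyl ketone
Product: 11 (2S,4S)-2-[3-bromo-2-methyl-5-(triisopropylsilyloxy)phenyl]-5-chloro-4-hydroxy-2-methylpentyl acetate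
Conditions: (S)-2-methyl-CBS-oxazaborolidine (15 mol %), BH3·SMe2, THF, −20 °C; MeOH
Reagents that add atoms: none
Why: Corey–Bakshi–Shibata reduction with reagent control (CH2Cl as the small group, the neopentyl-type CH2 as the large group) sets the carbinol centre that becomes C2 with its 2α-oxygen; acetate and aryl bromide are inert to the borane at −20 °C.

Step 7
Reactants: 11 the chlorohydrin
Product: 12 (S)-2-[3-bromo-2-methyl-5-(triisopropylsilyloxy)phenyl]-2-methyl-3-[(S)-oxiran-2-yl]propyl acetate
Conditions: KN(SiMe3)2 (1.05 equiv), THF, −78 → 0 °C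
Reagents that add atoms: none
Why: Intramolecular Williamson closure (3-exo-tet) of the alkoxide onto the primary chloride is much faster than acyl transfer; the C2 centre is not touched.

Step 8
Reactants: 12 the aryl epoxide
Product: 13 [(1S,3S,4aS)-5-bromo-3-hydroxy-1,4a-dimethyl-7-oxo-1,2,3,4,4a,7-hexahydronaphthalen-1-yl]methyl acetate (labdane: 9-bromo-2α-hydroxy-7-oxo-5,8-dien-19-yl acetate, ring A closed)
Conditions: SnCl4 (1.2 equiv), CH2Cl2, −78 → −30 °C; aq. NaHCO3
Reagents that add atoms: none
Why: Proposed new method: SnCl4 activates the terminal epoxide and the arene attacks the primary carbon C1 through the ring carbon para to the silyloxy group (ipso to CH3) in a six-membered chair (attack at C2 would need a five-membered closure, and the ortho carbon C6 is shielded by the bulky silyl ether), after which chloride removes the silyl group from the silyloxy-arenium ion to give the cross-conjugated dienone; backside opening forces the epoxide oxygen equatorial, so the C2 centre fixes the new C10 centre (CH3 β) and the pre-set C4 centre places CH2OAc axial, cis to that methyl; the closest known chemistry is the Lewis-acid cyclialkylation of 4-aryl-1,2-epoxybutanes to 2-tetralols and the Ar2-6 ipso-cyclisations of phenols and anisoles that give 4a-methyl dienones (intramolecular dearomative Friedel–Crafts alkylation).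

Step 9
Reactants: 14 (Z)-3-methylpent-2-en-4-yn-1-ol
Product: 15 (Z)-3-methylpenta-2,4-dien-1-ol
Conditions: H2 (1 atm), Pd/CaCO3 poisoned with Pb(OAc)2, quinoline, EtOAc, 0 °C, stopped at 1 equiv H2
Reagents that add atoms: none
Why: Lindlar semihydrogenation of the terminal alkyne stops at the vinyl group and leaves the trisubstituted Z alkene, which already has the C13 geometry of the target.

Step 10
Reactants: 15 (Z)-3-methylpenta-2,4-dien-1-ol; 13 the β-bromodienone
Product: 17 [(1S,3R,4aR)-3-hydroxy-5-[(3Z)-5-hydroxy-3-methylpent-3-en-1-yl]-1,4a-dimethyl-7-oxo-1,2,3,4,4a,7-hexahydronaphthalen-1-yl]methyl acetate, via B-alkyl-9-BBN borane 16 (not isolated)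
Conditions: 9-BBN-H (2.2 equiv), THF, 0 °C → rt; then 13, Pd(dppf)Cl2 (5 mol %), AsPh3, Cs2CO3, DMF/H2O, rt
Reagents that add atoms: 9-borabicyclo[3.3.1]nonane (boron groups of 16), B1C2CCCC1CCC2
Why: 9-BBN adds anti-Markovnikov to the monosubstituted vinyl group only (the first equivalent is consumed by the OH), and the B-alkyl Suzuki–Miyaura coupling with the β-bromoenone forms C9–C11 with retention of the Z alkene; the descriptor changes at C2 and C10 are CIP effects only.

Step 11
Reactants: 17 the dienone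
Product: 18 [(1S,3R,4aR,5S,8aR)-3-hydroxy-5-[(3Z)-5-hydroxy-3-methylpent-3-en-1-yl]-1,4a-dimethyl-7-oxodecahydronaphthalen-1-yl]methyl acetate
Conditions: [(Ph3P)CuH]6 (1.0 equiv of hexamer), H2O (10 equiv), THF/toluene, rt → 40 °C
Reagents that add atoms: none
Why: Stryker conjugate reduction touches only the two enone C=C bonds (isolated alkene, acetate and alcohols survive), and hydride is delivered to C9 and then C5 from the α face, opposite the axial C10 methyl and the axial CH2OAc, giving 9α-H (side chain equatorial) and the trans ring fusion (5α-H), as in additions to C1 of steroidal 1,4-dien-3-ones and to 5-enes.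

Step 12
Reactants: 18 the saturated 7-ketone
Product: 19 [(1S,3R,4aR,5S,6R,8aR)-6-[(dimethylamino)methyl]-3-hydroxy-5-[(3Z)-5-hydroxy-3-methylpent-3-en-1-yl]-1,4a-dimethyl-7-oxodecahydronaphthalen-1-yl]methyl acetate
Conditions: CH2=NMe2+ I− (1.3 equiv), MeCN, 50 °C; aq. NaHCO3
Reagents that add atoms: N,N-dimethylmethyleneiminium iodide (Eschenmoser's salt), C=[N+](C)C.[I-]
Why: Mannich aminomethylation through the thermodynamic enol, which in a trans-decalin 7-ketone lies toward C8 (the counterpart of C2 in 3-keto-5α-steroids); the new C8 centre equilibrates to the equatorial (α) position and is removed in step 14.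

Step 13
Reactants: 19 the Mannich base
Product: 20 [(1S,3R,4aR,5S,6R,7R,8aR)-6-[(dimethylamino)methyl]-3,7-dihydroxy-5-[(3Z)-5-hydroxy-3-methylpent-3-en-1-yl]-1,4a-dimethyldecahydronaphthalen-1-yl]methyl acetate
Conditions: LiBH(s-Bu)3 (L-Selectride, 3.5 equiv), THF, −78 °C; aq. NH4Cl
Reagents that add atoms: none
Why: The bulky trialkylborohydride attacks the cyclohexanone from the equatorial (β) direction and gives the axial 7α-alcohol (as in 3-keto-5α-steroids, which give 3α-alcohols); the acetate is not reduced at −78 °C.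

Step 14
Reactants: 20 the amino diol
Product: 22 [(1S,3R,4aS,5R,7R,8aR)-3,7-dihydroxy-5-[(3Z)-5-hydroxy-3-methylpent-3-en-1-yl]-1,4a-dimethyl-6-methylidenedecahydronaphthalen-1-yl]methyl acetate, via amine N-oxide 21 (not isolated)
Conditions: H2O2 (30 % aq.), MeOH, rt; excess peroxide destroyed; then DMSO, 90 °C
Reagents that add atoms: hydrogen peroxide (O of 21), OO
Why: N-Oxidation followed by Cope elimination; the syn elimination can only take the C8 hydrogen, so the exocyclic C8=C17 alkene forms next to the untouched 7α-hydroxyl, and H2O2 alone does not epoxidise the side-chain alkene.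

## Compound list
1 | 2,6-dibromotoluene | Cc1c(Br)cccc1Br | starting material
2 | 2-(3,5-dibromo-4-methylphenyl)-4,4,5,5-tetramethyl-1,3,2-dioxaborolane | Cc1c(Br)cc(cc1Br)B1OC(C)(C)C(C)(C)O1 | intermediate
3 | 3,5-dibromo-4-methylphenol | Cc1c(Br)cc(O)cc1Br | intermediate
4 | (3,5-dibromo-4-methylphenoxy)triisopropylsilane | Cc1c(Br)cc(O[Si](C(C)C)(C(C)C)C(C)C)cc1Br | intermediate
5 | 4-methylfuran-2(5H)-one | CC1=CC(=O)OC1 | starting material
6 | [3-bromo-2-methyl-5-(triisopropylsilyloxy)phenyl]lithium | Cc1c(Br)cc(O[Si](C(C)C)(C(C)C)C(C)C)cc1[Li] | intermediate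
7 | [3-bromo-2-methyl-5-(triisopropylsilyloxy)phenyl]dimethylalane | Cc1c(Br)cc(O[Si](C(C)C)(C(C)C)C(C)C)cc1[Al](C)C | intermediate
8 | (S)-4-[3-bromo-2-methyl-5-(triisopropylsilyloxy)phenyl]-4-methyldihydrofuran-2(3H)-one | C[C@@]1(c2cc(O[Si](C(C)C)(C(C)C)C(C)C)cc(Br)c2C)CC(=O)OC1 | intermediate
9 | (S)-4-[3-bromo-2-methyl-5-(triisopropylsilyloxy)phenyl]-1-chloro-5-hydroxy-4-methylpentan-2-one | OC[C@](C)(c1cc(O[Si](C(C)C)(C(C)C)C(C)C)cc(Br)c1C)CC(=O)CCl | intermediate
10 | (S)-2-[3-bromo-2-methyl-5-(triisopropylsilyloxy)phenyl]-5-chloro-2-methyl-4-oxopentyl acetate | CC(=O)OC[C@](C)(c1cc(O[Si](C(C)C)(C(C)C)C(C)C)cc(Br)c1C)CC(=O)CCl | intermediate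
11 | (2S,4S)-2-[3-bromo-2-methyl-5-(triisopropylsilyloxy)phenyl]-5-chloro-4-hydroxy-2-methylpentyl acetate | CC(=O)OC[C@](C)(c1cc(O[Si](C(C)C)(C(C)C)C(C)C)cc(Br)c1C)C[C@H](O)CCl | intermediate
12 | (S)-2-[3-bromo-2-methyl-5-(triisopropylsilyloxy)phenyl]-2-methyl-3-[(S)-oxiran-2-yl]propyl acetate | CC(=O)OC[C@](C)(c1cc(O[Si](C(C)C)(C(C)C)C(C)C)cc(Br)c1C)C[C@H]1CO1 | intermediate
13 | [(1S,3S,4aS)-5-bromo-3-hydroxy-1,4a-dimethyl-7-oxo-1,2,3,4,4a,7-hexahydronaphthalen-1-yl]methyl acetate | CC(=O)OC[C@@]1(C)C[C@H](O)C[C@]2(C)C(Br)=CC(=O)C=C12 | intermediate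
14 | (Z)-3-methylpent-2-en-4-yn-1-ol | C#C/C(C)=C\CO | starting material
15 | (Z)-3-methylpenta-2,4-dien-1-ol | C=C/C(C)=C\CO | intermediate
16 | 9-[(3Z)-5-(9-borabicyclo[3.3.1]nonan-9-yloxy)-3-methylpent-3-en-1-yl]-9-borabicyclo[3.3.1]nonane | C(C/C(C)=C\COB1C2CCCC1CCC2)B1C2CCCC1CCC2 | intermediate
17 | [(1S,3R,4aR)-3-hydroxy-5-[(3Z)-5-hydroxy-3-methylpent-3-en-1-yl]-1,4a-dimethyl-7-oxo-1,2,3,4,4a,7-hexahydronaphthalen-1-yl]methyl acetate | CC(=O)OC[C@@]1(C)C[C@H](O)C[C@]2(C)C(CC/C(C)=C\CO)=CC(=O)C=C12 | intermediate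
18 | [(1S,3R,4aR,5S,8aR)-3-hydroxy-5-[(3Z)-5-hydroxy-3-methylpent-3-en-1-yl]-1,4a-dimethyl-7-oxodecahydronaphthalen-1-yl]methyl acetate | CC(=O)OC[C@@]1(C)C[C@H](O)C[C@]2(C)[C@@H](CC/C(C)=C\CO)CC(=O)C[C@@H]12 | intermediate
19 | [(1S,3R,4aR,5S,6R,8aR)-6-[(dimethylamino)methyl]-3-hydroxy-5-[(3Z)-5-hydroxy-3-methylpent-3-en-1-yl]-1,4a-dimethyl-7-oxodecahydronaphthalen-1-yl]methyl acetate | CC(=O)OC[C@@]1(C)C[C@H](O)C[C@]2(C)[C@@H](CC/C(C)=C\CO)[C@H](CN(C)C)C(=O)C[C@@H]12 | intermediate
20 | [(1S,3R,4aR,5S,6R,7R,8aR)-6-[(dimethylamino)methyl]-3,7-dihydroxy-5-[(3Z)-5-hydroxy-3-methylpent-3-en-1-yl]-1,4a-dimethyldecahydronaphthalen-1-yl]methyl acetate | CC(=O)OC[C@@]1(C)C[C@H](O)C[C@]2(C)[C@@H](CC/C(C)=C\CO)[C@H](CN(C)C)[C@H](O)C[C@@H]12 | intermediate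
21 | N-oxide of 20 | CC(=O)OC[C@@]1(C)C[C@H](O)C[C@]2(C)[C@@H](CC/C(C)=C\CO)[C@H](C[N+](C)(C)[O-])[C@H](O)C[C@@H]12 | intermediate
22 | [(1S,3R,4aS,5R,7R,8aR)-3,7-dihydroxy-5-[(3Z)-5-hydroxy-3-methylpent-3-en-1-yl]-1,4a-dimethyl-6-methylidenedecahydronaphthalen-1-yl]methyl acetate | C=C1[C@H](O)C[C@H]2[C@@](C)(COC(C)=O)C[C@H](O)C[C@]2(C)[C@H]1CC/C(C)=C\CO | target

## Step count and risks
Total steps: 14. Longest linear sequence: 13 (steps 1–8 and 10–14; step 9 is a one-step side branch).

Most likely to fail: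

1. Step 8, the dearomatising ring closure. Attack through the ortho carbon C6 (giving an aromatic tetralin) or Lewis-acid opening or rearrangement of the epoxide may compete with ipso attack at the hindered methyl-bearing carbon. The fallback changes the activation mode. It sets out from 12: Bu4NF buffered with AcOH removes the silyl group to give the free phenol epoxide F4, and its phenoxide (Cs2CO3, DMF, high dilution, 60 °C) closes ring A by anionic para C-alkylation on the primary epoxide carbon (phenoxide Ar2-6 dienone synthesis). O-alkylation is geometrically impossible, and the route is rejoined at 13.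

2. Step 3, the conjugate arylation. The ortho-methyl aryl group and the butenolide acceptor are both beyond the usual scope, so yield or ee may be poor. The fallback builds C4 by a symmetry-breaking oxidation instead and sets out from 4. Mono Suzuki coupling with isopropenylboronic acid pinacol ester (Pd(PPh3)4, K3PO4) gives the isopropenyl arene F1. A [2+2] cycloaddition with dichloroketene (Cl3CCOCl, Zn–Cu couple) gives the dichlorocyclobutanone F2. Zn in AcOH gives the prochiral 3-aryl-3-methylcyclobutanone F3. An enantioselective Baeyer–Villiger oxidation (Sc(OTf)3 with a chiral N,N'-dioxide ligand and H2O2, or a Baeyer–Villiger monooxygenase) then differentiates the two enantiotopic acyl–CH2 bonds and comes back to the route at lactone 8.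

3. Step 12, regiochemistry of the Mannich reaction (C8 against C6). The fallback makes the C7–C8 enol derivative regiospecifically and sets out from 17. Copper hydride catalysis (Cu(OAc)2·H2O, 1,2-bis(diphenylphosphino)benzene, Et3SiH) reduces only the less hindered C8=C9 enone in the 1,4 sense and silylates both hydroxyls, giving the silyl dienol ether F5, which cannot be reduced further. Eschenmoser's salt attacks F5 at C8, and acidic work-up gives the enone Mannich base F6. Conjugate reduction of the remaining C5=C6 bond with [(Ph3P)CuH]6 and H2O returns to the route at 19.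

Further compounds
F1 | step 3 | triisopropyl[3-bromo-4-methyl-5-(prop-1-en-2-yl)phenoxy]silane | CC(=C)c1cc(O[Si](C(C)C)(C(C)C)C(C)C)cc(Br)c1C
F2 | step 3 | 3-[3-bromo-2-methyl-5-(triisopropylsilyloxy)phenyl]-2,2-dichloro-3-methylcyclobutan-1-one (racemic) | CC1(CC(=O)C1(Cl)Cl)c1cc(O[Si](C(C)C)(C(C)C)C(C)C)cc(Br)c1C
F3 | step 3 | 3-[3-bromo-2-methyl-5-(triisopropylsilyloxy)phenyl]-3-methylcyclobutan-1-one | CC1(CC(=O)C1)c1cc(O[Si](C(C)C)(C(C)C)C(C)C)cc(Br)c1C
F4 | step 8 | (S)-2-(3-bromo-5-hydroxy-2-methylphenyl)-2-methyl-3-[(S)-oxiran-2-yl]propyl acetate | CC(=O)OC[C@](C)(c1cc(O)cc(Br)c1C)C[C@H]1CO1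
F5 | step 12 | tris(triethylsilyl) derivative of 17 reduced at C9: 7-silyloxy-5,7-diene with silyl ethers at O2 and O15 | CC(=O)OC[C@@]1(C)C[C@H](O[Si](CC)(CC)CC)C[C@]2(C)[C@@H](CC/C(C)=C\CO[Si](CC)(CC)CC)C=C(O[Si](CC)(CC)CC)C=C12
F6 | step 12 | 8α-[(dimethylamino)methyl]-5-en-7-one: 19 with the C5=C6 double bond still in place | CC(=O)OC[C@@]1(C)C[C@H](O)C[C@]2(C)[C@@H](CC/C(C)=C\CO)[C@H](CN(C)C)C(=O)C=C12
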